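The numbers of this flask are invented; the rest is arithmetic.

The ratio of X to E in the charge is 2.00, so even with every bit of E spent 0.500 mM of X stays, and we may treat X as a slowly falling background to E; what we must choose is the level of X to reckon with.

    E + X → E.X (k1 = 87 M⁻¹ s⁻¹)
    Z + E.X → Z.E.X (k2 = 140 M⁻¹ s⁻¹)
    Z + Z.E.X ⇌ D, settled at all times (K3 = 1900 M⁻¹)

| flask | E | X | Z | remark | time |
|---|---|---|---|---|---|
| theta | 0.50 mM | 1.00 mM | 0.500 mM | one stirred flow tank at steady state, fed with the mixture as stated, mean residence time 6.0 s |  |
| delta | 0.50 mM (fed, over 3.00 s) | 1.00 mM | 0.500 mM | a stirred flask in which E is dosed at a steady rate over 3.00 s without added volume, worked up at 6.0 s | 6.0 s |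
| alpha | 0.50 mM | 1.00 mM (fed, over 3.00 s) | 0.500 mM | a stirred flask in which X is dosed at a steady rate over 3.00 s without added volume, worked up at 6.0 s | 6.0 s |
| zeta | 0.50 mM | 1.00 mM | 0.500 mM | a closed flask charged with all of it at once and left for 6.0 s | 6.0 s |

* the set-up with the highest amount of E.X at the outlet or at the end, in percent of the E put in ("none" if the first two lie within 2 percentage points) (theta / delta / alpha / zeta / none)
* amount of E.X at the outlet or at the end, in percent of the E put in, theta
* amount of E.X at the outlet or at the end, in percent of the E put in, delta
* amount of E.X at the outlet or at the end, in percent of the E put in, alpha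
* amount of E.X at the outlet or at the end, in percent of the E put in, zeta

- for Z.E.X the D are counted in
- the stated concentrations are those of everything mixed, before any reaction; amounts are the same in each set-up
- the feed brings no volume worth counting
- run time (delta): 6.0 s

We climb the ladder from the fastest rung. The pairing of Z with Z.E.X to D is held at balance throughout, with 0.95 as its constant times Z at the start in zeta, and it stands downstream of E.X. Next comes the run, 6.0 s, and it is shorter than the making time of E.X at charged X, 11.5 s, and the spending time at charged Z, 14.3 s, so zeta ends with E unfinished.

For zeta we take a making constant a and a spending constant b, and E.X is a/(b−a) times (e^(−at) − e^(−bt)). At charged X and Z this gives 32.6%. But that reckoning loses 0.203 mM of E and so of X, which puts the straight-line mean of X at 0.898 mM. The rate constant of step 1 times this mean X is the mean making constant, a pseudo-first-order constant, 0.0782 s⁻¹. With it, and Z left at its charge, zeta comes to 30.1%, so taking X at its mean rather than at its charge lowers our reckoned answer by 2.5 percentage points.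

For theta, with a residence time equal to 6.0 s, the steady balances give aτ over one plus aτ, times one over one plus bτ, which is 22.5%. A dose over 3.00 s holds the dosed reagent at 0.750 of its charge on average, so the making exponent drops from 0.469 to 0.352. We put delta and alpha below zeta without a number, and our pick for first place is zeta, above theta.

The forecast names zeta, with 22.3% for theta, 25.7% for delta, 25.7% for alpha and 30.2% for zeta, holding that “dosing either E or X delays formation by about the same amount”.

The simulation puts zeta first, with 22.4% for theta, 25.4% for delta, 25.5% for alpha and 30.2% for zeta. With the turning of Z + E.X into Z.E.X struck out, zeta holds 37.4% of its E as E.X, and the mean making constant, 0.0782 s⁻¹, gives 37.4% for that case. Carried to theta with the same step struck out, it gives 31.9%, and the tank holds 30.7%.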